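**Plan**
- Retrosynthesis: the three benzyl ethers and two aryl C–Cl bonds come off last. Both aryl–C(=O) bonds and both aryl–O bonds of the two 2,4-dihydroxyphenyl ketones are then cut in one operation (four bonds), giving benzofuran diacid 6 and two molecules of a chloro(benzyloxy)aryne stored as silyl triflate 12.
- Enabling feature: the carbonyl carbon on C3 of the furan ring and the carbonyl carbon ending the C5 propyl chain are each bonded to a resorcinol ring carbon whose ring neighbour carries a hydroxyl oxygen. This acyl/oxygen 1,2-pattern is what an aryne leaves when it inserts into the CO–OH bond of a carboxylic acid.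
- Diacid 6 is cut at C3–C3a and O1–C2 of the furan ring, back to para-substituted phenol 3 and aroylacetate 2.
- Forward: the furan ring is annulated onto the benzene ring of 3, the esters are hydrolysed, both resorcinol rings are attached together by double aryne insertion, and one hydrogenolysis removes chlorine and benzyl.
- Stereochemistry: the target has no stereocentre. The only control needed is regiochemical, supplied by a chlorine on the aryne that is removed at the end.

Key step: step 8

Remark: compounds 1, 3 and 7 are taken as purchasable, as are 1-(benzyloxy)-4-ethynylbenzene and 2,4-dimethoxyphenylmagnesium bromide used in the fallbacks.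

**Route**

Step 1
Reactants: 1 4'-(benzyloxy)acetophenone
Product: 2 methyl 3-[4-(benzyloxy)phenyl]-3-oxopropanoate
Conditions: NaH (2.5 equiv), (MeO)2CO (3 equiv), THF, reflux; then aq. HCl
Reagents that add atoms: dimethyl carbonate, COC(=O)OC
Why: Crossed Claisen condensation (methoxycarbonylation of the methyl ketone enolate) should be driven to completion by irreversible deprotonation of the beta-keto ester formed, and the aryl benzyl ether is inert to hydride base.

Step 2
Reactants: 2 methyl 3-[4-(benzyloxy)phenyl]-3-oxopropanoate; 3 methyl 3-(4-hydroxyphenyl)propanoate (3 equiv, excess recoverable)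
Product: 5 methyl 2-[4-(benzyloxy)phenyl]-5-(3-methoxy-3-oxopropyl)-1-benzofuran-3-carboxylate, via alpha-aryl keto ester 4 (not isolated)
Conditions: FeCl3·6H2O (10 mol%), (t-BuO)2 (2 equiv), ClCH2CH2Cl, 100 °C, sealed tube
Reagents that add atoms: none
Why: Iron-catalysed oxidative cross-dehydrogenative coupling of the keto ester, bound as its enolate to trivalent iron, with the phenol ortho carbon (peroxide as terminal oxidant), followed by Lewis-acid cyclodehydration of the phenol oxygen onto the aryl ketone, is established for para-substituted phenols and aroylacetates; the blocked para position forces ortho coupling and hence the 5-substituted 2-aryl-3-carboxylate.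

Step 3
Reactants: 5 methyl 2-[4-(benzyloxy)phenyl]-5-(3-methoxy-3-oxopropyl)-1-benzofuran-3-carboxylate
Product: 6 2-[4-(benzyloxy)phenyl]-5-(2-carboxyethyl)-1-benzofuran-3-carboxylic acid
Conditions: NaOH (aq., excess), THF/MeOH, 65 °C; then aq. HCl to pH 2
Reagents that add atoms: sodium hydroxide, [Na+].[OH-]
Why: Saponification of both methyl esters should proceed on heating (the conjugated, hindered C3 ester is the slower one), and the benzyl ether and benzofuran are stable to hydroxide.

Step 4
Reactants: 7 4-(benzyloxy)phenol
Product: 8 4-(benzyloxy)-2-chlorophenol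
Conditions: SO2Cl2 (1.0 equiv), i-Bu2NH (5 mol%), toluene, 0 °C to rt
Reagents that add atoms: sulfuryl chloride, O=S(=O)(Cl)Cl
Why: Amine-catalysed electrophilic aromatic chlorination is directed ortho to the free hydroxyl, the stronger activator, with the para position blocked, as known for 4-alkoxyphenols, and one equivalent of reagent should limit reaction to monochlorination.

Step 5
Reactants: 8 4-(benzyloxy)-2-chlorophenol
Product: 9 4-(benzyloxy)-2-bromo-6-chlorophenol
Conditions: NBS (1.0 equiv), i-Pr2NH (10 mol%), CH2Cl2, 0 °C
Reagents that add atoms: N-bromosuccinimide, O=C1CCC(=O)N1Br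
Why: Amine-mediated ortho-bromination of phenols should place bromine at the only remaining position ortho to the hydroxyl, which outcompetes the positions next to the weaker benzyloxy donor.

Step 6
Reactants: 9 4-(benzyloxy)-2-bromo-6-chlorophenol
Product: 10 [4-(benzyloxy)-2-bromo-6-chlorophenoxy]trimethylsilane
Conditions: (Me3Si)2NH, THF, 70 °C; evaporate
Reagents that add atoms: hexamethyldisilazane, C[Si](C)(C)N[Si](C)(C)C
Why: O-Silylation of a phenol with hexamethyldisilazane is clean and releases only ammonia, so the moisture-sensitive silyl ether can be used after evaporation.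

Step 7
Reactants: 10 [4-(benzyloxy)-2-bromo-6-chlorophenoxy]trimethylsilane
Product: 12 4-(benzyloxy)-2-chloro-6-(trimethylsilyl)phenyl trifluoromethanesulfonate, via lithium 4-(benzyloxy)-2-chloro-6-(trimethylsilyl)phenoxide 11 (not isolated)
Conditions: n-BuLi (1.1 equiv), THF, −100 to −80 °C; then Tf2O (1.2 equiv), −100 to −78 °C
Reagents that add atoms: trifluoromethanesulfonic anhydride, O=S(=O)(OS(=O)(=O)C(F)(F)F)C(F)(F)F
Why: Bromine–lithium exchange is much faster than chlorine exchange or benzylic deprotonation at this temperature, the aryllithium undergoes the 1,3 oxygen-to-carbon silyl shift (retro-Brook rearrangement), and the phenoxide is triflated in the same flask, which is the standard entry to ortho-silylaryl triflates; the lithiated carbon is not adjacent to chlorine, so no aryne forms prematurely.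

Step 8
Reactants: 6 2-[4-(benzyloxy)phenyl]-5-(2-carboxyethyl)-1-benzofuran-3-carboxylic acid; 12 4-(benzyloxy)-2-chloro-6-(trimethylsilyl)phenyl trifluoromethanesulfonate (3 equiv)
Product: 14 {2-[4-(benzyloxy)phenyl]-5-{3-[4-(benzyloxy)-2-chloro-6-hydroxyphenyl]-3-oxopropyl}-1-benzofuran-3-yl}[4-(benzyloxy)-2-chloro-6-hydroxyphenyl]methanone (dichloro tri-O-benzyl isolophirone C), via 5-(benzyloxy)-3-chlorobenzyne 13 (not isolated)
Conditions: CsF (8 equiv), THF, 125 °C, sealed tube; then aq. NH4Cl
Reagents that add atoms: none
Why: Fluoride removes the trimethylsilyl group of 12 and triflate departs to give aryne 13; each cesium carboxylate of 6 adds to the aryne carbon that carried silicon, and the aryl anion generated next to the new ester attacks its carbonyl through a transient four-membered alkoxide that opens to the ortho-acyl phenoxide, so the aryne C≡C ends up inserted into the carboxyl C–O bond. The closest known reaction is the CsF-mediated insertion of silylaryl-triflate-derived arynes into the C–O bond of aliphatic and aromatic carboxylic acids in hot THF, applied here twice on one diacid. No ring is closed in the product and no stereocentre is created. The selectivity required is regiochemical: oxygen must bond to the aryne carbon remote from chlorine, so that the acyl group ends para and the hydroxyl meta to the benzyloxy group; the inductively withdrawing chlorine flanking the triple bond distorts the aryne toward attack at the distal carbon and stabilises the developing negative charge beside itself, which should override the weaker, opposite bias of the more remote benzyloxy group. Acyl transfer is favoured over protonation of the aryl anion by the aprotic medium and high temperature, and the chelated ortho-acyl phenoxides formed are poor nucleophiles toward the excess aryne.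

Step 9
Reactants: 14 dichloro tri-O-benzyl isolophirone C
Product: 15 isolophirone C, (2,4-dihydroxyphenyl){5-[3-(2,4-dihydroxyphenyl)-3-oxopropyl]-2-(4-hydroxyphenyl)-1-benzofuran-3-yl}methanone
Conditions: H2 (1 atm), Pd/C (10%), NaOAc (3 equiv), MeOH/EtOAc, rt
Reagents that add atoms: none
Why: Palladium-catalysed hydrogenolysis cleaves the three aryl benzyl ethers and, with acetate taking up HCl, the two aryl C–Cl bonds activated by the ortho carbonyl, while the hydrogen-bonded, electron-rich ortho-hydroxyaryl ketones and the tetrasubstituted furan C2=C3 bond should be reduced much more slowly.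

**Compound list**
1 | 4'-(benzyloxy)acetophenone | CC(=O)c1ccc(OCc2ccccc2)cc1 | starting material
2 | methyl 3-[4-(benzyloxy)phenyl]-3-oxopropanoate | COC(=O)CC(=O)c1ccc(OCc2ccccc2)cc1 | intermediate
3 | methyl 3-(4-hydroxyphenyl)propanoate | COC(=O)CCc1ccc(O)cc1 | starting material
4 | methyl 3-[4-(benzyloxy)phenyl]-2-[2-hydroxy-5-(3-methoxy-3-oxopropyl)phenyl]-3-oxopropanoate (racemic, not isolated) | COC(=O)CCc1ccc(O)c(c1)C(C(=O)OC)C(=O)c1ccc(OCc2ccccc2)cc1 | intermediate
5 | methyl 2-[4-(benzyloxy)phenyl]-5-(3-methoxy-3-oxopropyl)-1-benzofuran-3-carboxylate | COC(=O)CCc1ccc2oc(-c3ccc(OCc4ccccc4)cc3)c(C(=O)OC)c2c1 | intermediate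
6 | 2-[4-(benzyloxy)phenyl]-5-(2-carboxyethyl)-1-benzofuran-3-carboxylic acid | OC(=O)CCc1ccc2oc(-c3ccc(OCc4ccccc4)cc3)c(C(=O)O)c2c1 | intermediate
7 | 4-(benzyloxy)phenol | Oc1ccc(OCc2ccccc2)cc1 | starting material
8 | 4-(benzyloxy)-2-chlorophenol | Oc1ccc(OCc2ccccc2)cc1Cl | intermediate
9 | 4-(benzyloxy)-2-bromo-6-chlorophenol | Oc1c(Br)cc(OCc2ccccc2)cc1Cl | intermediate
10 | [4-(benzyloxy)-2-bromo-6-chlorophenoxy]trimethylsilane | C[Si](C)(C)Oc1c(Br)cc(OCc2ccccc2)cc1Cl | intermediate
11 | lithium 4-(benzyloxy)-2-chloro-6-(trimethylsilyl)phenoxide (not isolated) | [Li+].[O-]c1c(Cl)cc(OCc2ccccc2)cc1[Si](C)(C)C | intermediate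
12 | 4-(benzyloxy)-2-chloro-6-(trimethylsilyl)phenyl trifluoromethanesulfonate | C[Si](C)(C)c1cc(OCc2ccccc2)cc(Cl)c1OS(=O)(=O)C(F)(F)F | intermediate
13 | 5-(benzyloxy)-3-chlorobenzyne (5-(benzyloxy)-3-chloro-1,2-didehydrobenzene, not isolated) | ClC1=CC(OCc2ccccc2)=CC#C1 | intermediate
14 | dichloro tri-O-benzyl isolophirone C, {2-[4-(benzyloxy)phenyl]-5-{3-[4-(benzyloxy)-2-chloro-6-hydroxyphenyl]-3-oxopropyl}-1-benzofuran-3-yl}[4-(benzyloxy)-2-chloro-6-hydroxyphenyl]methanone | O=C(CCc1ccc2oc(-c3ccc(OCc4ccccc4)cc3)c(C(=O)c3c(Cl)cc(OCc4ccccc4)cc3O)c2c1)c1c(Cl)cc(OCc2ccccc2)cc1O | intermediate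
15 | isolophirone C | O=C(CCc1ccc2oc(-c3ccc(O)cc3)c(C(=O)c3ccc(O)cc3O)c2c1)c1ccc(O)cc1O | target

**Step count and risks**
Total steps: 9 (steps 1–3 to the diacid, steps 4–7 to the aryne precursor, steps 8 and 9 in common).
Longest linear sequence: 6 steps (7 → 8 → 9 → 10 → 12 → 14 → 15, steps 4–9).

Steps most likely to fail:

1. Step 8. The double insertion may stall through protonation of the ortho-chloroaryl anion before acyl transfer (leaving aryl esters), through loss of chloride from that anion, through erosion of regioselectivity, or through O-arylation of the product phenoxides by excess aryne; the hindered C3 carboxylate is the more exposed of the two. Fallback by organometallic acylation: setting out from 6, activation with carbonyldiimidazole and treatment with N,O-dimethylhydroxylamine hydrochloride in CH2Cl2 would give the bis-Weinreb amide 2-[4-(benzyloxy)phenyl]-N-methoxy-5-{3-[methoxy(methyl)amino]-3-oxopropyl}-N-methyl-1-benzofuran-3-carboxamide F1. Addition of excess 2,4-dimethoxyphenylmagnesium bromide in THF (0 °C to rt) to both amides would give the diketone O-benzyl tetra-O-methyl isolophirone C F2. BBr3 in CH2Cl2 (−78 °C to rt) would then cleave the four methyl ethers and the benzyl ether, coming back to the route at 15.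

2. Step 2. The radical oxidant may abstract hydrogen from the benzylic ether CH2 of the keto ester, or the phenol may undergo oxidative self-coupling, so that cross-coupling and annulation are inefficient. Fallback by palladium-mediated ring construction: setting out from 3, ortho-iodination (N-iodosuccinimide, cat. TsOH, MeCN, rt) would give methyl 3-(4-hydroxy-3-iodophenyl)propanoate F3. Sonogashira coupling with 1-(benzyloxy)-4-ethynylbenzene (PdCl2(PPh3)2, CuI, Et3N, THF, rt) would give methyl 3-(3-{[4-(benzyloxy)phenyl]ethynyl}-4-hydroxyphenyl)propanoate F4. Oxidative carbonylative annulation (PdI2, thiourea, CBr4, Cs2CO3, CO 1 atm, MeOH, 40 °C) would then close the furan ring with the C3 methyl ester in place, coming back to the route at 5.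

3. Step 9. Hydrogenation may over-reduce the aryl ketone carbonyls or the furan double bond before the hindered chlorides are removed, or chloride may slow the catalyst so that dechlorination is incomplete. Fallback separating the two tasks without H2: setting out from 14, homogeneous hydrodechlorination (Pd(OAc)2 cat., polymethylhydrosiloxane, aq. KF, THF, rt) would give tri-O-benzyl isolophirone C F5. Lewis-acid debenzylation (BCl3, pentamethylbenzene, CH2Cl2, −78 °C) would then come back to the route at 15.

**Further compounds**
F1 | step 8 | 2-[4-(benzyloxy)phenyl]-N-methoxy-5-{3-[methoxy(methyl)amino]-3-oxopropyl}-N-methyl-1-benzofuran-3-carboxamide | CON(C)C(=O)CCc1ccc2oc(-c3ccc(OCc4ccccc4)cc3)c(C(=O)N(C)OC)c2c1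
F2 | step 8 | O-benzyl tetra-O-methyl isolophirone C, {2-[4-(benzyloxy)phenyl]-5-[3-(2,4-dimethoxyphenyl)-3-oxopropyl]-1-benzofuran-3-yl}(2,4-dimethoxyphenyl)methanone | O=C(CCc1ccc2oc(-c3ccc(OCc4ccccc4)cc3)c(C(=O)c3ccc(OC)cc3OC)c2c1)c1ccc(OC)cc1OC
F3 | step 2 | methyl 3-(4-hydroxy-3-iodophenyl)propanoate | COC(=O)CCc1ccc(O)c(I)c1
F4 | step 2 | methyl 3-(3-{[4-(benzyloxy)phenyl]ethynyl}-4-hydroxyphenyl)propanoate | COC(=O)CCc1ccc(O)c(C#Cc2ccc(OCc3ccccc3)cc2)c1
F5 | step 9 | tri-O-benzyl isolophirone C, {2-[4-(benzyloxy)phenyl]-5-{3-[4-(benzyloxy)-2-hydroxyphenyl]-3-oxopropyl}-1-benzofuran-3-yl}[4-(benzyloxy)-2-hydroxyphenyl]methanone | O=C(CCc1ccc2oc(-c3ccc(OCc4ccccc4)cc3)c(C(=O)c3ccc(OCc4ccccc4)cc3O)c2c1)c1ccc(OCc2ccccc2)cc1O
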